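**Plan**

- Retrosynthesis cuts the butenolide at C15–C5′ (vinylogous aldol of an E-enal), the enal at C14–C15 and C13–C16 (methylalumination and hydroxymethylation of a C13 alkyne), the C6–O bond (remote oxidation from O18), and finally C4–C5 and C9–C10 of the decalin.
- The decalin cut rests on one feature: C4 bears an oxygenated carbon (C18) beside an unoxidised C3, and C8 bears the exocyclic methylene C17. Ring A can therefore start at a C4/C18 epoxide and ring B can end at a C17 allylsilane on an acyclic C8=C9 alkene.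
- Forward, a linear chain is built (alkyne methylalumination for E-C5=C10, enol phosphate coupling for the C8=C9 allylsilane, propargylation for C12–C14); the methyl ketone is epoxidised; ring A and then ring B close in one operation.
- O18 then delivers oxygen to C6, the alkyne becomes the E-enal, and the butenolide is attached last.
- Stereochemistry: C4 from the catalyst-made (R)-epoxide with inversion; C5, C9, C10 from the chair–chair fold of the polyene; C6 from α-face capture of the C6 radical; C15 and C5′ from a BINOL–titanium-controlled vinylogous Mukaiyama aldol.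

Key step: step 12

Numbering: labdane numbers (C1–C20) are used for chain and decalin atoms throughout; C2′–C5′ are the butenolide carbons. Bicyclic compounds are in the normal labdane series (H-5α, H-9α, CH3-10β; C18 = equatorial 4α-CH2O, C19 = axial 4β-CH3).
Assumption: the sense of induction in the two ligand-controlled steps (11 and 21) is taken from the parent reactions; if either proves opposite, the antipodal binaphthol is used.

**Route**

Step 1
Reactants: 1 2-(3-chloropropyl)-2-methyl-1,3-dioxolane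
Product: 2 2-methyl-2-(pent-4-yn-1-yl)-1,3-dioxolane
Conditions: HC≡CLi·H2NCH2CH2NH2, NaI (cat.), DMSO, rt
Reagents that add atoms: lithium acetylide–ethylenediamine complex, [Li+].[C-]#C.NCCN
Why: Acetylide alkylation (SN2) of a primary chloride in DMSO should give the terminal alkyne (C5, C10), the ketal being inert to base.

Step 2
Reactants: 2 2-methyl-2-(pent-4-yn-1-yl)-1,3-dioxolane
Product: 5 (2E)-3-methyl-6-(2-methyl-1,3-dioxolan-2-yl)hex-2-en-1-ol, via alkenyldimethylalane 3 (not isolated), via lithium alkenyl(butyl)dimethylalanate 4 (not isolated)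
Conditions: Me3Al, Cp2ZrCl2 (0.2 equiv), H2O (1.5 equiv), CH2Cl2, −23 °C; then n-BuLi, THF, −78 °C; (CH2O)n, −78 °C → rt
Reagents that add atoms: trimethylaluminium, C[Al](C)C; formaldehyde (from paraformaldehyde), C=O
Why: Negishi carboalumination adds CH3 and Al syn across the terminal alkyne with Al on the terminal carbon, and hydroxymethylation of the alanate with retention fixes the E geometry of C5=C10; the water-accelerated, cold protocol is chosen so that the dioxolane should survive Me3Al.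

Step 3
Reactants: 5 (2E)-3-methyl-6-(2-methyl-1,3-dioxolan-2-yl)hex-2-en-1-ol
Product: 6 2-[(4E)-6-bromo-4-methylhex-4-en-1-yl]-2-methyl-1,3-dioxolane
Conditions: CBr4, PPh3, 2,6-lutidine, CH2Cl2, −20 → 0 °C
Reagents that add atoms: carbon tetrabromide, BrC(Br)(Br)Br
Why: Appel bromination displaces the alkoxyphosphonium group by SN2 without allylic transposition or loss of alkene geometry, and the buffered neutral medium spares the ketal.

Step 4
Reactants: 6 2-[(4E)-6-bromo-4-methylhex-4-en-1-yl]-2-methyl-1,3-dioxolane; 7 methyl acetoacetate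
Product: 9 methyl (6E)-7-methyl-10-(2-methyl-1,3-dioxolan-2-yl)-3-oxodec-6-enoate, via acetoacetate dianion 8 (not isolated)
Conditions: 7, NaH, THF, 0 °C; n-BuLi, 0 °C; then 6, 0 °C
Reagents that add atoms: none
Why: Dianion alkylation of a β-keto ester: the more basic γ-carbanion is alkylated selectively by the allylic bromide and forms the C6–C7 bond.

Step 5
Reactants: 9 methyl (6E)-7-methyl-10-(2-methyl-1,3-dioxolan-2-yl)-3-oxodec-6-enoate
Product: 10 methyl (2Z,6E)-3-[(diethoxyphosphoryl)oxy]-7-methyl-10-(2-methyl-1,3-dioxolan-2-yl)deca-2,6-dienoate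
Conditions: NaH, Et2O, 0 °C; ClP(O)(OEt)2, 0 °C
Reagents that add atoms: diethyl chlorophosphate, CCOP(=O)(Cl)OCC
Why: O-phosphorylation of the chelated sodium enolate in ether should give the enol phosphate with the phosphate cis to the ester (Z), which presets the geometry of the C8=C9 alkene.

Step 6
Reactants: 10 methyl (2Z,6E)-3-[(diethoxyphosphoryl)oxy]-7-methyl-10-(2-methyl-1,3-dioxolan-2-yl)deca-2,6-dienoate; 11 (trimethylsilyl)methylmagnesium chloride
Product: 12 methyl (2Z,6E)-7-methyl-10-(2-methyl-1,3-dioxolan-2-yl)-3-[(trimethylsilyl)methyl]deca-2,6-dienoate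
Conditions: Ni(acac)2 (5 mol %), THF, 0 °C → rt
Reagents that add atoms: none
Why: Nickel-catalysed Kumada-type coupling of an enol phosphate with a Grignard reagent proceeds with retention, so CH2SiMe3 (C17) sits cis to the ester carbon (C11) and C7 trans to C11; at 0 °C coupling should outpace addition to the ester.

Step 7
Reactants: 12 methyl (2Z,6E)-7-methyl-10-(2-methyl-1,3-dioxolan-2-yl)-3-[(trimethylsilyl)methyl]deca-2,6-dienoate
Product: 13 (2Z,6E)-7-methyl-10-(2-methyl-1,3-dioxolan-2-yl)-3-[(trimethylsilyl)methyl]deca-2,6-dien-1-ol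
Conditions: iBu2AlH (2.2 equiv), CH2Cl2, −78 °C
Reagents that add atoms: none
Why: 1,2-Reduction of the unsaturated ester by the aluminium hydride gives the allylic alcohol and leaves alkene geometry, ketal and allylsilane untouched.

Step 8
Reactants: 13 (2Z,6E)-7-methyl-10-(2-methyl-1,3-dioxolan-2-yl)-3-[(trimethylsilyl)methyl]deca-2,6-dien-1-ol
Product: 14 2-[(4E,8Z)-10-bromo-4-methyl-8-[(trimethylsilyl)methyl]deca-4,8-dien-1-yl]-2-methyl-1,3-dioxolane
Conditions: CBr4, PPh3, 2,6-lutidine, CH2Cl2, −40 → −10 °C; used at once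
Reagents that add atoms: carbon tetrabromide, BrC(Br)(Br)Br
Why: Appel bromination under cold, buffered conditions gives the primary allylic bromide by SN2; because this γ-silyl allylic bromide can undergo 1,4-elimination it is carried on without chromatography.

Step 9
Reactants: 14 2-[(4E,8Z)-10-bromo-4-methyl-8-[(trimethylsilyl)methyl]deca-4,8-dien-1-yl]-2-methyl-1,3-dioxolane; 15 1-(trimethylsilyl)propyne
Product: 17 2-methyl-2-[(4E,8Z)-4-methyl-13-(trimethylsilyl)-8-[(trimethylsilyl)methyl]trideca-4,8-dien-12-yn-1-yl]-1,3-dioxolane, via 3-lithio-1-(trimethylsilyl)propyne 16 (not isolated)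
Conditions: 15, n-BuLi, THF, −78 → −20 °C; then 14, −78 → −30 °C
Reagents that add atoms: none
Why: Propargylic lithiation and SN2 alkylation by the allylic bromide (the silyl group steers reaction to the propargylic carbon) forms C11–C12 and installs C13/C14 as a masked terminal alkyne, a spectator that is a poorer π-nucleophile than the allylsilane.

Step 10
Reactants: 17 2-methyl-2-[(4E,8Z)-4-methyl-13-(trimethylsilyl)-8-[(trimethylsilyl)methyl]trideca-4,8-dien-12-yn-1-yl]-1,3-dioxolane
Product: 18 (6E,10Z)-6-methyl-15-(trimethylsilyl)-10-[(trimethylsilyl)methyl]pentadeca-6,10-dien-14-yn-2-one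
Conditions: PPTS (cat.), acetone/H2O, 45 °C
Reagents that add atoms: water, O
Why: Acid-catalysed ketal hydrolysis with a weak acid that should not protodesilylate the allylsilane or the alkynylsilane liberates the methyl ketone.

Step 11
Reactants: 18 (6E,10Z)-6-methyl-15-(trimethylsilyl)-10-[(trimethylsilyl)methyl]pentadeca-6,10-dien-14-yn-2-one
Product: 19 (2R)-2-methyl-2-[(4E,8Z)-4-methyl-13-(trimethylsilyl)-8-[(trimethylsilyl)methyl]trideca-4,8-dien-12-yn-1-yl]oxirane
Conditions: Me3S(O)I, NaH, THF (ylide, 1.2 equiv); LaLi3[(R)-binaphthoxide]3 (5 mol %), (2,4,6-(MeO)3C6H2)3P=O (5 mol %), THF, rt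
Reagents that add atoms: trimethylsulfoxonium iodide, C[S+](C)(C)=O.[I-]
Why: Catalytic asymmetric Corey–Chaykovsky epoxidation of a methyl ketone: the lanthanum–lithium binaphthoxide complex binds the ketone and directs the sulfoxonium ylide to one carbonyl face, setting C4 as R, while alkenes and silanes are inert to the ylide.

Step 12
Reactants: 19 (2R)-2-methyl-2-[(4E,8Z)-4-methyl-13-(trimethylsilyl)-8-[(trimethylsilyl)methyl]trideca-4,8-dien-12-yn-1-yl]oxirane
Product: 20 14-(trimethylsilyl)-15,16-dinorlabd-8(17)-en-13-yn-18-ol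
Conditions: MeAlCl2 (1.5 equiv), CH2Cl2 (high dilution), −94 → −78 °C; then Et3N/MeOH
Reagents that add atoms: none
Why: MeAlCl2 binds the epoxide oxygen and weakens the C4–O bond; the C5=C10 alkene attacks C4 opposite to the leaving oxygen (6-endo, ring A), the tertiary C10 cation is taken by C9 of the allylsilane (6-endo, ring B), and the β-silyl cation at C8 loses Me3Si so that only the C8=C17 alkene can form. The closest known reaction type is the Lewis-acid epoxide-initiated, allylsilane-terminated polyene cyclisation. C4 is set by inversion of the (R)-epoxide centre; C5 and C10 by anti addition across the E C5=C10 alkene in a chair (trans fusion); C9 by the chair of ring B, in which C11, trans to C7 on the alkene, becomes equatorial. The step needs a concerted anti opening in the chair–chair fold with the aluminium-bound C18 oxymethyl group equatorial; this fold should be favoured because that bulky group would otherwise be syn-axial to the C10 methyl, leaving the small C19 methyl axial. High dilution, very low temperature and the strongly nucleophilic allylsilane are chosen so that ring closure should outrun the 1,2-hydride shift of the 2,2-disubstituted epoxide to an aldehyde. The alkynylsilane stays a spectator.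

Step 13
Reactants: 20 14-(trimethylsilyl)-15,16-dinorlabd-8(17)-en-13-yn-18-ol
Product: 21 14-(trimethylsilyl)-15,16-dinorlabd-8(17)-en-13-yn-18-yl nitrite
Conditions: NOCl (1.1 equiv), pyridine, −30 °C; used directly
Reagents that add atoms: nitrosyl chloride, O=NCl
Why: O-Nitrosation of the primary alcohol in pyridine is far faster than addition of NOCl to the isolated alkene at low temperature and gives the nitrite ester for the Barton reaction.

Step 14
Reactants: 21 14-(trimethylsilyl)-15,16-dinorlabd-8(17)-en-13-yn-18-yl nitrite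
Product: 22 18-hydroxy-14-(trimethylsilyl)-15,16-dinorlabd-8(17)-en-13-yn-6α-yl nitrate
Conditions: hν (Hg lamp, Pyrex), O2 stream, benzene, 10–15 °C
Reagents that add atoms: dioxygen, O=O
Why: Barton nitrite photolysis in the presence of oxygen: the O18 alkoxy radical abstracts the equatorial H-6α through a six-membered chair transition state (equatorial C18 is gauche to C6 and anti to C2, so only C6 is in reach), and the C6 radical should be captured by O2 and NO on the α face, away from the axial C19 and C20 methyls, giving the equatorial 6α-nitrate.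

Step 15
Reactants: 22 18-hydroxy-14-(trimethylsilyl)-15,16-dinorlabd-8(17)-en-13-yn-6α-yl nitrate
Product: 23 14-(trimethylsilyl)-15,16-dinorlabd-8(17)-en-13-yne-6α,18-diol
Conditions: Zn dust, AcOH/THF, rt
Reagents that add atoms: none
Why: Reductive cleavage of the O–NO2 bond of a nitrate ester by zinc frees the 6α-alcohol with retention, since the C6–O bond is not broken.

Step 16
Reactants: 23 14-(trimethylsilyl)-15,16-dinorlabd-8(17)-en-13-yne-6α,18-diol
Product: 24 15,16-dinorlabd-8(17)-en-13-yne-6α,18-diol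
Conditions: K2CO3, MeOH, rt
Reagents that add atoms: none
Why: Base-mediated methanolysis of the C(sp)–Si bond unmasks the terminal alkyne; the diol is inert.

Step 17
Reactants: 24 15,16-dinorlabd-8(17)-en-13-yne-6α,18-diol
Product: 25 6α,18-bis(triethylsilyloxy)-15,16-dinorlabd-8(17)-en-13-yne
Conditions: TESOTf (2.5 equiv), 2,6-lutidine, CH2Cl2, −78 → 0 °C
Reagents that add atoms: triethylsilyl trifluoromethanesulfonate, CC[Si](CC)(CC)OS(=O)(=O)C(F)(F)F
Why: Silylation with a silyl triflate and a hindered base protects both the neopentyl primary and the hindered secondary alcohol as ethers that tolerate organoaluminium, organolithium and Lewis-acid conditions and are removed by fluoride.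

Step 18
Reactants: 25 6α,18-bis(triethylsilyloxy)-15,16-dinorlabd-8(17)-en-13-yne
Product: 28 (13E)-6α,18-bis(triethylsilyloxy)labda-8(17),13-dien-15-ol, via alkenyldimethylalane 26 (not isolated), via lithium alkenyl(butyl)dimethylalanate 27 (not isolated)
Conditions: Me3Al, Cp2ZrCl2 (0.3 equiv), H2O (1.5 equiv), CH2Cl2, −23 °C; then n-BuLi, THF, −78 °C; (CH2O)n, −78 °C → rt
Reagents that add atoms: trimethylaluminium, C[Al](C)C; formaldehyde (from paraformaldehyde), C=O
Why: Negishi carboalumination (syn methylalumination of the terminal alkyne; the 1,1-disubstituted C8=C17 alkene is inert to the achiral zirconocene) and hydroxymethylation of the alanate install C16 and C15 with E geometry at C13=C14.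

Step 19
Reactants: 28 (13E)-6α,18-bis(triethylsilyloxy)labda-8(17),13-dien-15-ol
Product: 29 (13E)-6α,18-bis(triethylsilyloxy)labda-8(17),13-dien-15-al
Conditions: MnO2 (activated, excess), CH2Cl2, rt
Reagents that add atoms: none
Why: Chemoselective oxidation of the allylic alcohol by MnO2 gives the E-enal without alkene isomerisation.

Step 20
Reactants: 30 4-methylfuran-2(5H)-one
Product: 31 trimethyl[(4-methylfuran-2-yl)oxy]silane
Conditions: TMSOTf, Et3N, Et2O, 0 °C; distilled
Reagents that add atoms: trimethylsilyl trifluoromethanesulfonate, C[Si](C)(C)OS(=O)(=O)C(F)(F)F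
Why: Soft enolisation and O-silylation of the butenolide gives the 2-silyloxyfuran, the dienolate equivalent for the vinylogous Mukaiyama aldol reaction.

Step 21
Reactants: 29 (13E)-6α,18-bis(triethylsilyloxy)labda-8(17),13-dien-15-al; 31 trimethyl[(4-methylfuran-2-yl)oxy]silane
Product: 32 (13E,15S)-15-[(2S)-3-methyl-5-oxo-2,5-dihydrofuran-2-yl]-6α,18-bis(triethylsilyloxy)labda-8(17),13-dien-15-ol
Conditions: Ti(OiPr)4/(R)-BINOL (20 mol %), Et2O, −20 °C; then citric acid, MeOH, 0 °C
Reagents that add atoms: none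
Why: Vinylogous Mukaiyama aldol reaction: the silyloxyfuran reacts through C5′ with the titanium-bound enal, the BINOL–titanium Lewis acid is expected to expose the Re face of the aldehyde (15S), and the open transition state of Lewis-acid-mediated silyloxyfuran additions should favour the threo (like) adduct (5′S); the distant decalin centres give no control, so both new centres rest on the catalyst, and brief acidic methanolysis removes the transferred trimethylsilyl group.

Step 22
Reactants: 32 (13E,15S)-15-[(2S)-3-methyl-5-oxo-2,5-dihydrofuran-2-yl]-6α,18-bis(triethylsilyloxy)labda-8(17),13-dien-15-ol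
Product: 33 (13E,15S)-15-[(2S)-3-methyl-5-oxo-2,5-dihydrofuran-2-yl]labda-8(17),13-diene-6α,15,18-triol (CNP0221530.1)
Conditions: HF·pyridine, pyridine/THF, 0 °C → rt
Reagents that add atoms: none
Why: Fluoride-mediated desilylation under buffered, non-basic conditions removes both triethylsilyl ethers without the base-induced epimerisation or retro-aldol cleavage to which the butenolide is prone, and gives the target.

**Compound list**

1 | 2-(3-chloropropyl)-2-methyl-1,3-dioxolane | CC1(CCCCl)OCCO1 | starting material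
2 | 2-methyl-2-(pent-4-yn-1-yl)-1,3-dioxolane | CC1(CCCC#C)OCCO1 | intermediate
3 | dimethyl[(1E)-2-methyl-5-(2-methyl-1,3-dioxolan-2-yl)pent-1-en-1-yl]alane (not isolated) | C[Al](C)/C=C(\C)CCCC1(C)OCCO1 | intermediate
4 | lithium butyl(dimethyl)[(1E)-2-methyl-5-(2-methyl-1,3-dioxolan-2-yl)pent-1-en-1-yl]alanate (not isolated) | [Li+].CCCC[Al-](C)(C)/C=C(\C)CCCC1(C)OCCO1 | intermediate
5 | (2E)-3-methyl-6-(2-methyl-1,3-dioxolan-2-yl)hex-2-en-1-ol | OC/C=C(\C)CCCC1(C)OCCO1 | intermediate
6 | 2-[(4E)-6-bromo-4-methylhex-4-en-1-yl]-2-methyl-1,3-dioxolane | BrC/C=C(\C)CCCC1(C)OCCO1 | intermediate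
7 | methyl acetoacetate | CC(=O)CC(=O)OC | starting material
8 | methyl acetoacetate dianion, lithium sodium salt (not isolated) | COC(=O)[CH-]C(=O)[CH2-].[Na+].[Li+] | intermediate
9 | methyl (6E)-7-methyl-10-(2-methyl-1,3-dioxolan-2-yl)-3-oxodec-6-enoate | COC(=O)CC(=O)CC/C=C(\C)CCCC1(C)OCCO1 | intermediate
10 | methyl (2Z,6E)-3-[(diethoxyphosphoryl)oxy]-7-methyl-10-(2-methyl-1,3-dioxolan-2-yl)deca-2,6-dienoate | COC(=O)/C=C(\OP(=O)(OCC)OCC)CC/C=C(\C)CCCC1(C)OCCO1 | intermediate
11 | (trimethylsilyl)methylmagnesium chloride | C[Si](C)(C)C[Mg]Cl | starting material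
12 | methyl (2Z,6E)-7-methyl-10-(2-methyl-1,3-dioxolan-2-yl)-3-[(trimethylsilyl)methyl]deca-2,6-dienoate | COC(=O)/C=C(\C[Si](C)(C)C)CC/C=C(\C)CCCC1(C)OCCO1 | intermediate
13 | (2Z,6E)-7-methyl-10-(2-methyl-1,3-dioxolan-2-yl)-3-[(trimethylsilyl)methyl]deca-2,6-dien-1-ol | OC/C=C(\C[Si](C)(C)C)CC/C=C(\C)CCCC1(C)OCCO1 | intermediate
14 | 2-[(4E,8Z)-10-bromo-4-methyl-8-[(trimethylsilyl)methyl]deca-4,8-dien-1-yl]-2-methyl-1,3-dioxolane | BrC/C=C(\C[Si](C)(C)C)CC/C=C(\C)CCCC1(C)OCCO1 | intermediate
15 | 1-(trimethylsilyl)propyne | CC#C[Si](C)(C)C | starting material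
16 | 3-lithio-1-(trimethylsilyl)propyne (not isolated) | [Li]CC#C[Si](C)(C)C | intermediate
17 | 2-methyl-2-[(4E,8Z)-4-methyl-13-(trimethylsilyl)-8-[(trimethylsilyl)methyl]trideca-4,8-dien-12-yn-1-yl]-1,3-dioxolane | C[Si](C)(C)C#CCC/C=C(\C[Si](C)(C)C)CC/C=C(\C)CCCC1(C)OCCO1 | intermediate
18 | (6E,10Z)-6-methyl-15-(trimethylsilyl)-10-[(trimethylsilyl)methyl]pentadeca-6,10-dien-14-yn-2-one | CC(=O)CCC/C(C)=C/CC/C(C[Si](C)(C)C)=C/CCC#C[Si](C)(C)C | intermediate
19 | (2R)-2-methyl-2-[(4E,8Z)-4-methyl-13-(trimethylsilyl)-8-[(trimethylsilyl)methyl]trideca-4,8-dien-12-yn-1-yl]oxirane (key-step precursor) | C[C@]1(CO1)CCC/C(C)=C/CC/C(C[Si](C)(C)C)=C/CCC#C[Si](C)(C)C | intermediate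
20 | 14-(trimethylsilyl)-15,16-dinorlabd-8(17)-en-13-yn-18-ol (key-step product) | C=C1CC[C@H]2[C@](C)(CO)CCC[C@]2(C)[C@H]1CCC#C[Si](C)(C)C | intermediate
21 | 14-(trimethylsilyl)-15,16-dinorlabd-8(17)-en-13-yn-18-yl nitrite | C=C1CC[C@H]2[C@](C)(CON=O)CCC[C@]2(C)[C@H]1CCC#C[Si](C)(C)C | intermediate
22 | 18-hydroxy-14-(trimethylsilyl)-15,16-dinorlabd-8(17)-en-13-yn-6α-yl nitrate | C=C1C[C@H](O[N+](=O)[O-])[C@H]2[C@](C)(CO)CCC[C@]2(C)[C@H]1CCC#C[Si](C)(C)C | intermediate
23 | 14-(trimethylsilyl)-15,16-dinorlabd-8(17)-en-13-yne-6α,18-diol | C=C1C[C@H](O)[C@H]2[C@](C)(CO)CCC[C@]2(C)[C@H]1CCC#C[Si](C)(C)C | intermediate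
24 | 15,16-dinorlabd-8(17)-en-13-yne-6α,18-diol | C=C1C[C@H](O)[C@H]2[C@](C)(CO)CCC[C@]2(C)[C@H]1CCC#C | intermediate
25 | 6α,18-bis(triethylsilyloxy)-15,16-dinorlabd-8(17)-en-13-yne | C=C1C[C@H](O[Si](CC)(CC)CC)[C@H]2[C@](C)(CO[Si](CC)(CC)CC)CCC[C@]2(C)[C@H]1CCC#C | intermediate
26 | dimethyl[(13E)-6α,18-bis(triethylsilyloxy)-15-norlabda-8(17),13-dien-14-yl]alane (not isolated) | C=C1C[C@H](O[Si](CC)(CC)CC)[C@H]2[C@](C)(CO[Si](CC)(CC)CC)CCC[C@]2(C)[C@H]1CC/C(C)=C/[Al](C)C | intermediate
27 | lithium butyl(dimethyl)[(13E)-6α,18-bis(triethylsilyloxy)-15-norlabda-8(17),13-dien-14-yl]alanate (not isolated) | [Li+].C=C1C[C@H](O[Si](CC)(CC)CC)[C@H]2[C@](C)(CO[Si](CC)(CC)CC)CCC[C@]2(C)[C@H]1CC/C(C)=C/[Al-](C)(C)CCCC | intermediate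
28 | (13E)-6α,18-bis(triethylsilyloxy)labda-8(17),13-dien-15-ol | C=C1C[C@H](O[Si](CC)(CC)CC)[C@H]2[C@](C)(CO[Si](CC)(CC)CC)CCC[C@]2(C)[C@H]1CC/C(C)=C/CO | intermediate
29 | (13E)-6α,18-bis(triethylsilyloxy)labda-8(17),13-dien-15-al | C=C1C[C@H](O[Si](CC)(CC)CC)[C@H]2[C@](C)(CO[Si](CC)(CC)CC)CCC[C@]2(C)[C@H]1CC/C(C)=C/C=O | intermediate
30 | 4-methylfuran-2(5H)-one | CC1=CC(=O)OC1 | starting material
31 | trimethyl[(4-methylfuran-2-yl)oxy]silane | Cc1coc(O[Si](C)(C)C)c1 | intermediate
32 | (13E,15S)-15-[(2S)-3-methyl-5-oxo-2,5-dihydrofuran-2-yl]-6α,18-bis(triethylsilyloxy)labda-8(17),13-dien-15-ol | C=C1C[C@H](O[Si](CC)(CC)CC)[C@H]2[C@](C)(CO[Si](CC)(CC)CC)CCC[C@]2(C)[C@H]1CC/C(C)=C/[C@H](O)[C@H]1OC(=O)C=C1C | intermediate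
33 | (13E,15S)-15-[(2S)-3-methyl-5-oxo-2,5-dihydrofuran-2-yl]labda-8(17),13-diene-6α,15,18-triol (CNP0221530.1) | C=C1C[C@H](O)[C@H]2[C@](C)(CO)CCC[C@]2(C)[C@H]1CC/C(C)=C/[C@H](O)[C@H]1OC(=O)C=C1C | target

**Totals**

Total steps: 22. Longest linear sequence: 21 (steps 1–19, 21, 22; step 20 prepares 31).

**Steps most likely to fail**

1. Step 12 (key step). The aluminium-bound 2,2-disubstituted epoxide may ionise to an open C4 cation before C5 bonds. That opens a 1,2-hydride shift from C18 to the α-methyl aldehyde, erodes transfer of configuration to C4, or lets the chain fold with the oxymethyl group axial.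
 Fallback (sets out from 19, returns at 20): the initiator becomes a trisubstituted C3/C4 epoxide, a well-precedented initiator class whose C3 carbinol centre carries the stereochemical information through the cyclisation; the extra C3 hydroxyl is removed afterwards. 19 is rearranged on purpose with MeAl(OAr)2 (Ar = 4-bromo-2,6-di-tert-butylphenyl, CH2Cl2, −78 °C; Meinwald rearrangement) to the α-methyl aldehyde F1. IBX (DMSO, 70 °C) dehydrogenates it to the (E)-2-methyl enal F2, and NaBH4/CeCl3·7H2O reduces this to the E-allylic alcohol F3. Sharpless epoxidation [Ti(OiPr)4, L-(+)-diethyl tartrate, t-BuOOH, −20 °C] gives the (2S,3S)-epoxy alcohol F4, which TBSCl/imidazole converts into the silyl ether F5. MeAlCl2 (CH2Cl2, −78 °C) closes rings A and B by endo opening at C4 and gives the 3β-hydroxy-18-silyloxy bicycle F6; the E-CH2OSi group becomes the equatorial C18. Barton–McCombie deoxygenation through the xanthate F7 (NaH, CS2, MeI; then Bu3SnH, AIBN, toluene, 100 °C) gives the 3-deoxy silyl ether F8, and HF·pyridine frees 20.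

2. Step 14. β-Scission of the O18 alkoxy radical (loss of C18 as formaldehyde) may compete with the 1,5-hydrogen transfer from C6, and capture of the C6 radical by O2 may not be fully α-selective.
 Fallback (sets out from 20, returns at 23): the C6–O bond is made by ring closure, so its configuration is fixed by geometry. 20 is oxidised (TEMPO, PhI(OAc)2, MeCN/H2O) to the C18 carboxylic acid F9 and converted [(COCl)2, then NH3] into the primary amide F10. Photolysis with PhI(OAc)2/I2 (N-iodoamide; Hofmann–Löffler–Freytag-type 1,5-hydrogen transfer from C6 to the amidyl nitrogen, displacement of the 6-iodide by the amide oxygen, hydrolysis of the iminolactone) gives the 18,6α-lactone F11; only a 6α C–O bond can close this five-membered ring onto the equatorial C18. LiAlH4 (THF, 0 °C) reduces it to diol 23.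

3. Step 21. Catalyst control over the aldehyde face and over the threo/erythro ratio may be incomplete with the 4-methyl-substituted silyloxyfuran, and attack through C3′ may compete.
 Fallback (sets out from 29, returns at 33): both centres are set by an auxiliary-controlled aldol and the butenolide is built afterwards. The boron enolate (Bu2BOTf, Et3N, CH2Cl2, −78 → 0 °C) of (R)-4-benzyl-3-[(4-methoxybenzyloxy)acetyl]oxazolidin-2-one adds to 29 in an Evans syn-aldol reaction to give the imide F12 (15S; C5′ with the spatial arrangement of 33). MeNH(OMe)·HCl/Me3Al gives the Weinreb amide F13, TESOTf/2,6-lutidine its silyl ether F14, and MeMgBr the methyl ketone F15 (C4′ and its methyl). DDQ removes the 4-methoxybenzyl group to give the α-hydroxy ketone F16. Ph3P=C=C=O (toluene, 80 °C; O-acylation, then intramolecular Wittig reaction) closes the ring to the tris(triethylsilyl) butenolide F17, which HF·pyridine converts into 33.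

**Further compounds**

F1 | step 12 | (6E,10Z)-2,6-dimethyl-15-(trimethylsilyl)-10-[(trimethylsilyl)methyl]pentadeca-6,10-dien-14-ynal (C2 unassigned) | O=CC(C)CCC/C(C)=C/CC/C(C[Si](C)(C)C)=C/CCC#C[Si](C)(C)C
F2 | step 12 | (2E,6E,10Z)-2,6-dimethyl-15-(trimethylsilyl)-10-[(trimethylsilyl)methyl]pentadeca-2,6,10-trien-14-ynal | O=C/C(C)=C/CC/C(C)=C/CC/C(C[Si](C)(C)C)=C/CCC#C[Si](C)(C)C
F3 | step 12 | (2E,6E,10Z)-2,6-dimethyl-15-(trimethylsilyl)-10-[(trimethylsilyl)methyl]pentadeca-2,6,10-trien-14-yn-1-ol | OC/C(C)=C/CC/C(C)=C/CC/C(C[Si](C)(C)C)=C/CCC#C[Si](C)(C)C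
F4 | step 12 | {(2S,3S)-2-methyl-3-[(3E,7Z)-3-methyl-12-(trimethylsilyl)-7-[(trimethylsilyl)methyl]dodeca-3,7-dien-11-yn-1-yl]oxiran-2-yl}methanol | OC[C@]1(C)O[C@H]1CC/C(C)=C/CC/C(C[Si](C)(C)C)=C/CCC#C[Si](C)(C)C
F5 | step 12 | tert-butyldimethylsilyl ether of F4 | CC(C)(C)[Si](C)(C)OC[C@]1(C)O[C@H]1CC/C(C)=C/CC/C(C[Si](C)(C)C)=C/CCC#C[Si](C)(C)C
F6 | step 12 | 18-(tert-butyldimethylsilyloxy)-14-(trimethylsilyl)-15,16-dinorlabd-8(17)-en-13-yn-3β-ol | C=C1CC[C@H]2[C@](C)(CO[Si](C)(C)C(C)(C)C)[C@@H](O)CC[C@]2(C)[C@H]1CCC#C[Si](C)(C)C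
F7 | step 12 | O-[18-(tert-butyldimethylsilyloxy)-14-(trimethylsilyl)-15,16-dinorlabd-8(17)-en-13-yn-3β-yl] S-methyl dithiocarbonate | C=C1CC[C@H]2[C@](C)(CO[Si](C)(C)C(C)(C)C)[C@@H](OC(=S)SC)CC[C@]2(C)[C@H]1CCC#C[Si](C)(C)C
F8 | step 12 | 18-(tert-butyldimethylsilyloxy)-14-(trimethylsilyl)-15,16-dinorlabd-8(17)-en-13-yne | C=C1CC[C@H]2[C@](C)(CO[Si](C)(C)C(C)(C)C)CCC[C@]2(C)[C@H]1CCC#C[Si](C)(C)C
F9 | step 14 | 14-(trimethylsilyl)-15,16-dinorlabd-8(17)-en-13-yn-18-oic acid | C=C1CC[C@H]2[C@](C)(C(=O)O)CCC[C@]2(C)[C@H]1CCC#C[Si](C)(C)C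
F10 | step 14 | 14-(trimethylsilyl)-15,16-dinorlabd-8(17)-en-13-yn-18-amide | C=C1CC[C@H]2[C@](C)(C(N)=O)CCC[C@]2(C)[C@H]1CCC#C[Si](C)(C)C
F11 | step 14 | 14-(trimethylsilyl)-15,16-dinorlabd-8(17)-en-13-yn-18,6α-olide | C=C1C[C@H](O3)[C@H]2[C@](C)(C3=O)CCC[C@]2(C)[C@H]1CCC#C[Si](C)(C)C
F12 | step 21 | Evans syn-aldol imide of 29: (4R)-4-benzyl-oxazolidin-2-one N-acylated by the (13E)-15(S)-hydroxy-5′-(4-methoxybenzyloxy) acid chain, 6α,18-bis(triethylsilyl) ether | C=C1C[C@H](O[Si](CC)(CC)CC)[C@H]2[C@](C)(CO[Si](CC)(CC)CC)CCC[C@]2(C)[C@H]1CC/C(C)=C/[C@H](O)[C@@H](OCc1ccc(OC)cc1)C(=O)N1[C@H](Cc2ccccc2)COC1=O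
F13 | step 21 | corresponding N-methoxy-N-methylamide (15-hydroxy, 5′-O-(4-methoxybenzyl)) | C=C1C[C@H](O[Si](CC)(CC)CC)[C@H]2[C@](C)(CO[Si](CC)(CC)CC)CCC[C@]2(C)[C@H]1CC/C(C)=C/[C@H](O)[C@@H](OCc1ccc(OC)cc1)C(=O)N(C)OC
F14 | step 21 | 15-O-triethylsilyl ether of F13 | C=C1C[C@H](O[Si](CC)(CC)CC)[C@H]2[C@](C)(CO[Si](CC)(CC)CC)CCC[C@]2(C)[C@H]1CC/C(C)=C/[C@H](O[Si](CC)(CC)CC)[C@@H](OCc1ccc(OC)cc1)C(=O)N(C)OC
F15 | step 21 | methyl ketone: 5′-(4-methoxybenzyloxy)-15-(triethylsilyloxy) chain ending in C4′(=O)CH3 | C=C1C[C@H](O[Si](CC)(CC)CC)[C@H]2[C@](C)(CO[Si](CC)(CC)CC)CCC[C@]2(C)[C@H]1CC/C(C)=C/[C@H](O[Si](CC)(CC)CC)[C@@H](OCc1ccc(OC)cc1)C(C)=O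
F16 | step 21 | α-hydroxy methyl ketone (5′-OH free, 15-O-triethylsilyl) | C=C1C[C@H](O[Si](CC)(CC)CC)[C@H]2[C@](C)(CO[Si](CC)(CC)CC)CCC[C@]2(C)[C@H]1CC/C(C)=C/[C@H](O[Si](CC)(CC)CC)[C@@H](O)C(C)=O
F17 | step 21 | 6α,15,18-tris(triethylsilyl) ether of 33 | C=C1C[C@H](O[Si](CC)(CC)CC)[C@H]2[C@](C)(CO[Si](CC)(CC)CC)CCC[C@]2(C)[C@H]1CC/C(C)=C/[C@H](O[Si](CC)(CC)CC)[C@H]1OC(=O)C=C1C
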